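**The question.** Four flasks of solid first end groups stirred with second end groups are to be ranked by their links, as a share of the solid charged, after 10 h.

| flask | solid first end groups | second end groups | remark | time |
|---|---|---|---|---|
| delta | 0.74 M | 1.8 M | run made earlier |  |
| eta | 2.9 M | 1.8 M | run made earlier |  |
| noon | 0.60 M | 1.80 M |  | 10 h |
| dawn | 0.50 M | 1.80 M |  | 10 h |
| midnight | 2.0 M | 1.80 M |  | 10 h |
| summer | 1.2 M | 1.80 M |  | 10 h |

- delta (time / h: links / %, solid first end groups / %): 0.500: 1.7, 76.3; 1.00: 6.7, 55.0; 1.50: 12.8, 33.8; 2.50: 29.0, 0; 4.00: 48.3, 0; 8.00: 57.5, 0
- eta (time / h: links / %, solid first end groups / %): 0.500: 1.1, 92.9; 1.33: 2.6, 85.0; 2.50: 7.3, 73.9; 4.00: 14.8, 61.4; 5.00: 17.6, 53.3; 8.00: 23.9, 32.0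

(standard deviation of a reading: 0.5 percentage points)

- the flasks by amount of links, in percent of the solid first end groups charged, highest first, at 10 h (noon / dawn / midnight / summer)
- the amount of links, in percent of the solid first end groups charged of the flask you put first, at 10 h
- the amount of links, in percent of the solid first end groups charged of the flask you put last, at 10 h

- at the start none of the solid first end groups is in solution
- what has only dissolved of solid first end groups counts as not reacted

**End state.** In the delta run the solid read 0% at 2.50 h, and links reached 57.5% at 8.00 h. Take that last reading as an end state, with each link using one of each end group and freeing one by-product. It gives 0.419 for the link quotient: cL squared over cA times cB, with cA and cB taken as charges minus links.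

**Four shares.** Holding this quotient on each charge leaves a quadratic in cL. Dawn reckons to 0.327 M, or 65.4%. Noon reckons to 61.8%, summer to 47.5% and midnight to 37.2%. So by this reckoning dawn stands first and midnight last.

**Weak link.** The eta run lost solid at about 0.235 M h⁻¹, so midnight's solid lasts about 8.49 h, close under 10 h. Yet the eta readings at 8.00 h, with solid still present and taken off cA as well, already give a quotient of 0.339. On midnight's charge that quotient reckons to 34.9%, a lower estimate beside 37.2%.

**The forecast.** It ranked dawn > noon > summer > midnight, with 65.5% and 37.2%: “both runs fit a reversible reaction that also releases a by-product”.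

**The flasks.** They give dawn > noon > summer > midnight, with 63.3% and 35.7%.

    first end groups + second end groups ⇌ links + by-product (K = 28.0, k = 0.00280 M⁻¹ min⁻¹)
    solid first end groups ⇌ first end groups, rate k2*(cs2 - [first end groups]) while solid is left; crystals form when [first end groups] > cs2 (solubility = 1.90 M, k = 0.00320 min⁻¹)
    links + by-product → side product (k = 0.00310 M⁻¹ min⁻¹)

**A neighbour.** The quotient 0.419 from delta is no equilibrium constant: the way back makes no difference to dawn's links. Dawn with 0.72 M of second end groups reckons by 0.419 to 46.6%, and that flask gives 46.8%. Of the solid charged in that flask, 43.1% stands as first end groups and 10.1% as side product.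

The readings are calculated on assumed constants; the scatter is artificial.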